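Adding free base to hurry these flasks is the mistake to avoid: Saturday's run had 2.2 equiv against Monday's 0.46 equiv, yet at 20.0 h their electrophile differs by 0.3 percentage points, less than the reading scatter.

all flasks: electrophile 0.80 M

| charge | nucleophile | free base | remark | time |
|---|---|---|---|---|
| Monday's | 1.8 equiv | 0.46 equiv | run made earlier |  |
| Saturday's | 1.8 equiv | 2.2 equiv | run made earlier |  |
| west | 1.80 equiv | 0.800 equiv |  | 30 h |
| north-east | 1.80 equiv | 1.60 equiv |  | 30 h |
| south-west | 1.80 equiv | 3.20 equiv |  | 30 h |

| run | time / h | electrophile / % | target / % |
|---|---|---|---|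
| Monday's | 3.00 | 94.9 | 4.2 |
| Monday's | 6.00 | 89.6 | 10.0 |
| Monday's | 10.0 | 83.3 | 15.2 |
| Monday's | 12.0 | 80.4 | 17.9 |
| Monday's | 15.0 | 76.5 | 20.8 |
| Monday's | 20.0 | 70.7 | 27.2 |
| Saturday's | 1.00 | 98.4 | 1.1 |
| Saturday's | 3.00 | 94.6 | 5.3 |
| Saturday's | 6.00 | 89.6 | 10.3 |
| Saturday's | 10.0 | 83.4 | 16.0 |
| Saturday's | 12.0 | 80.5 | 19.0 |
| Saturday's | 15.0 | 77.0 | 22.4 |
| Saturday's | 20.0 | 70.4 | 26.7 |

(standard deviation of a reading: 0.5 percentage points)

- the earlier runs were read with a standard deviation of 0.5 points

- part of the electrophile that has reacted at the end, west
- part of the electrophile that has reacted at the end, north-east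
- part of the electrophile that has reacted at the end, south-west
- what raising the equivalents of free base from its lowest to its highest value here does to the part of the electrophile that has reacted (changes below 5 percentage points count as none) (it rises / it falls / no change)

On the bench stand west, north-east and south-west, which differ in free base. Nucleophile is at 1.80 equiv, so electrophile is the limiting reagent. I reckon with rate = k[electrophile][nucleophile] and no base term. With x the part of the electrophile reacted and b the equivalents of nucleophile, this integrates to

ln[(b − x)/(b(1 − x))] = g(b − 1)t

The mean of the two runs at 20.0 h gives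

x = 29.4%, so g = 0.0106 /h

This g, the rate constant times [electrophile] as charged, is what I carry. Monday's reading at 6.00 h gives 0.0105 /h, so it holds steady. Solved for x at 30 h:

E = exp(g(b − 1)t) = 1.29

x = b(E − 1)/(bE − 1) = 39.6%

So when you come, expect that much reacted and 60.4% of the electrophile left. With no base term, my reckoning gives this figure for west, north-east and south-west alike. Leave the free base alone. South-west's 3.20 equiv lies above the tested 2.2 equiv, so I hold that flask more loosely.

The forecast gives 39.5% (37.5% to 42%) for west and north-east and 39.5% (35% to 43.5%) for south-west, with no change: “The rate therefore looks zero order in base over this range”.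

West gives 38.7%, north-east 39.3% and south-west 39.7%, a change of 0.98 points, under the 5 points margin, so no change.

    electrophile + nucleophile → acid set free + target (k = 2.19 × 10⁻⁴ /M/min)
    nucleophile + acid set free ⇌ protonated nucleophile, settled at all times (K = 411 /M)
    acid set free + free base ⇌ salt of the base, settled at all times (K = 1400 /M)
    electrophile + target → side product (k = 9.64 × 10⁻⁵ /M/min)
    nucleophile ⇌ dormant form (K = 5.30, k = 3.39 × 10⁻⁵ /min)

West, with the lowest base here, still holds 72% of its free base unbound at 30.0 h. For a flask like south-west with 0.720 equiv of nucleophile, g gives 0.915 for E and 18.0% reacted at 30.0 h, and that flask stands at 18.3%.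

The runs were computed with constants of no real substance, and the scatter is random.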